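Abbreviations used in names: ArAB = 2,6-dimethoxy-4-(2,4,6-trimethoxyphenoxy)phenyl (rings B and A); ArFG = 3,5-dimethoxy-4-(3,4,5-trimethoxyphenoxy)phenyl (rings F and G); ArEFG = 3,4,5-trimethoxy-2-(ArFG-oxy)phenyl (rings E, F, G). Rings are lettered A (2,4,6-trihydroxyphenyl end) to G (3,4,5-trihydroxyphenyl end). On each ring, carbon 1 is the ether carbon facing the G end, except ring C and ring E, where carbon 1 carries the ether to the next ring towards G and carbon 2 the ether towards A.

## Analysis of the target

The target is a linear chain of seven benzene rings joined only by six diaryl ether oxygens; it has eighteen free phenolic hydroxyls, no carbon–carbon bond between rings and no stereocenter. Ring A is a 2,4,6-trihydroxyphenyl group and ring G a 3,4,5-trihydroxyphenyl group. Rings B and F carry ethers on carbons 1 and 4 and hydroxyls on carbons 3 and 5, and ring D carries ethers on carbons 1 and 5 and hydroxyls on carbons 3 and 4. Rings C and E are pentaoxygenated, with ethers on carbons 1 and 2, hydroxyls on carbons 4, 5 and 6 and a single hydrogen on carbon 3. The free polyphenol is sensitive to oxidation, so all hydroxyls should travel masked and be released in the last step. The difficulty lies in the ethers: all rings are electron-rich, nothing activates nucleophilic aromatic substitution, and several oxygens sit between two ortho substituents. The worst case is the B–O–C ether: carbon 1 of ring B lies between two oxygenated carbons, and carbon 2 of ring C lies next to the oxygen that carries ring D. Ring B has no hydrogen next to carbon 1 from which an aryne could form, and an aryne across carbons 2 and 3 of ring C would be flanked by oxygen on both sides and offer no regiocontrol. The strategy rests on the substitution pattern of ring C: its five contiguous oxygens (on carbons 2, 1, 6, 5, 4) and lone hydrogen (carbon 3) map onto a squaric ester (carbons 4, 5, 6, 1) plus a 1-aryloxyvinyl group (carbons 2 and 3), so ring C can be built with the ring B oxygen already in place.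

## Retrosynthetic reasoning

51 is traced back to its octadecamethyl ether 50. Methyl is chosen because squarate 13 delivers two of the ring C oxygens as methoxy groups and all other building blocks are methoxyarenes; one global ether cleavage then ends the synthesis.

50 is cut at the C–O–D ether on the ring D side, giving trimer phenol 21 and tetramer 48. The cut divides the molecule three to four. The oxygen on carbon 1 of ring C is flanked twice and is a poor partner for metal-catalysed coupling, but carbon 1 of ring D has hydrogen on both sides and a methoxy group on carbon 3. The aryne 49 released from 48 should therefore take the phenoxide at carbon 1, remote from the flanking methoxy group.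

21 comes from 20 by removal of a methoxymethyl group, and 20 from phenol 19 by methylation. These two steps exchange the roles of the para oxygens on carbons 1 and 4 of ring C.

19 is opened at the ring C bond between carbons 3 and 4 (retro six-electron electrocyclization to ketene 17 through dienone 18) and the ketene is folded back to cyclobutenone 16. This removes the need for any aryl–oxygen coupling at the pentaoxygenated ring: the B–O–C oxygen is carried in as an enol ether oxygen, all five oxygens are in place before the ring exists, and the two para oxygens emerge differentiated.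

16 is the methoxymethyl ether of alcohol 15, which is cut between the carbinol carbon and the vinyl carbon into squarate 13 and vinyllithium 14, the latter released from stannane 12 by tin–lithium exchange. Exchange is preferred to deprotonation because rings A and B carry acidic hydrogens between two oxygens.

12 derives from ethynyl ether 11 by hydrostannation, 11 from dichlorovinyl ether 8, and 8 from phenol 5 and trichloroethylene 6 through 7. The hindered oxygen of 5 is thus bonded to a linear two-carbon unit and never to an aryl carbon.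

5 comes from benzyl ether 4, which is cut at the A–O–B ether into bromide 2 and phenol 3; 2 is the benzyl ether of 1. Here the hindered partner is the phenol and the bromide carbon is unhindered, so copper catalysis is adequate.

48 is traced through carbamate 46 and carbamate 42 to phenol 41 (ortho-silylation directed by the carbamate, then triflation), and 41 to aldehyde 39 by Baeyer–Villiger oxidation. The formyl group serves as a masked hydroxyl that survives the coupling steps.

39 is cut at the D–O–E ether into iodide 37 and phenol 38. Unlike the B–O–C ether, both carbons of this ether have only one ortho substituent, so ring E does not need de novo construction and an Ullmann coupling should do.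

37 is cut at the E–O–F ether into iodophenol 35 and silyl triflate 33 (through aryne 36). The doubly flanked oxygen on carbon 1 of ring E adds to an unhindered aryne carbon, the same logic as for the C–O–D ether. 35 comes from 34 by ortho-iodination.

33 is traced through carbamates 31 and 27 to phenol 26, 26 to aldehyde 24, and 24 is cut at the F–O–G ether into 22 and boronic acid 23, an oxidative copper coupling of a hindered phenol with an unhindered aryl donor.

## Alternatives that were turned down

Alternative 1: Both ethers of ring D are cut, and ring D arrives as the dichloroarene bound to a cyclopentadienylruthenium cation, A1. In one flask the phenoxide of 21 would displace the chlorine flanked by two hydrogens, the phenoxide of trimer A2 the chlorine next to methoxy, and irradiation would release A3, which is identical with 50.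
- For: the cationic complex accepts hindered phenoxides, two ethers form in one operation, and the end-game is shorter than the aryne route. On convergence at the centre it is stronger than the chosen route.
- Against: ruthenium is stoichiometric, the arene with two methoxy donors must first be complexed, and the order of substitution rests only on the steric difference between the two chlorines. The first aryloxy group also deactivates the complex toward the second substitution, which must occur next to a methoxy group.
- Comparison: it does not make ring C or ring E and leaves the B–O–C ether unsolved, so 21 would still have to come from the chosen key step. The chosen route offers a metal-free union whose regiochemistry is fixed by the aryne.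

Alternative 2: Ring A is cut at its carbon–carbon bonds 2–3 and 5–6. An alkoxide base would condense both methylene carbons of A5 with the two ester groups of the hexamer-oxy malonate A4 to give A6, with ring A as an aromatic triol diester.
- For: it is a classical phloroglucinol ring synthesis, and the ring A oxygen is never used in an aryl coupling.
- Against: it solves the easiest ether of the molecule, since the A–O–B bond yields to an ordinary Ullmann coupling. It needs the complete B-to-G hexamer first, so it is linear and places a double condensation at a crowded tertiary malonate carbon on the most valuable intermediate. Two ester groups must then be hydrolysed and decarboxylated before demethylation.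
- Comparison: it is longer, less convergent (six plus one) and leaves the B–O–C ether open; the chosen route spends its ring construction where coupling is not feasible.

Alternative 3: Ring D is cut at bonds 2–3 and 1–6. Heating cyclobutenone A7 with ethynyl ether A8 would give A9 by a Danheiser benzannulation (vinylketene, cycloaddition, ring opening, electrocyclization).
- For: both ethers of ring D are carried in, the polarity of the ynol ether fixes the regiochemistry, and the free hydroxyl on carbon 3 of ring D is a hydroxyl in the target. It is as convergent as the chosen union and needs no aryne precursor.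
- Against: A7, a 3-aryloxy-4-methoxycyclobutenone of tetramer size, has no reliable access. A8 is a heat-sensitive ynol ether that would itself be made from 21. The bimolecular cycloaddition of two large, labile partners must compete with their decomposition.
- Comparison: the chosen route places its one pericyclic risk early, on a small substrate and in a unimolecular step, and it makes the pentaoxygenated ring that alternative 3 presupposes.

Key step: step 9

Remark on the chemistry: phenols 3 and 34 are taken as catalogue compounds; each is otherwise one Baeyer–Villiger oxidation and hydrolysis away from the corresponding commercial benzaldehyde.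

## Route

Step 1
Reactants: 1 4-bromo-2,6-dimethoxyphenol
Product: 2 2-(benzyloxy)-5-bromo-1,3-dimethoxybenzene
Conditions: BnBr, K2CO3, DMF, rt
Reagents that add atoms: benzyl bromide, BrCc1ccccc1
Why: Williamson etherification of the phenoxide; the benzyl group keeps the ring B oxygen out of the copper coupling and is removed later without acid or base.

Step 2
Reactants: 2 2-(benzyloxy)-5-bromo-1,3-dimethoxybenzene; 3 2,4,6-trimethoxyphenol
Product: 4 2-(benzyloxy)-1,3-dimethoxy-5-(2,4,6-trimethoxyphenoxy)benzene
Conditions: CuI (10 mol %), picolinic acid (20 mol %), K3PO4, DMSO, 90 °C, Ar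
Reagents that add atoms: none
Why: Ullmann diaryl ether synthesis; the bromide carbon has hydrogen on both sides, so the hindrance lies only in the phenoxide, which the picolinate-ligated copper catalyst tolerates. Degassing protects the electron-rich phenol from oxidation.

Step 3
Reactants: 4 2-(benzyloxy)-1,3-dimethoxy-5-(2,4,6-trimethoxyphenoxy)benzene
Product: 5 2,6-dimethoxy-4-(2,4,6-trimethoxyphenoxy)phenol (ArAB–OH)
Conditions: H2 (1 atm), 10% Pd/C, EtOAc–MeOH, rt
Reagents that add atoms: none
Why: Hydrogenolysis of the benzyl ether; methyl and diaryl ethers are inert.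

Step 4
Reactants: 5 2,6-dimethoxy-4-(2,4,6-trimethoxyphenoxy)phenol; 6 trichloroethylene
Product: 8 (E)-1,2-dichlorovinyl ether ArAB–O–CCl=CHCl, via dichloroacetylene 7 (not isolated)
Conditions: K2CO3, DMF, 70 °C
Reagents that add atoms: none
Why: Base-induced loss of HCl from trichloroethylene gives dichloroacetylene, to which the phenoxide adds in anti fashion (vinylic substitution by elimination–addition). The hindered oxygen meets only a linear carbon.

Step 5
Reactants: 8 (E)-1,2-dichlorovinyl ether ArAB–O–CCl=CHCl
Product: 11 ethynyl ether ArAB–O–C≡CH, via chloroethynyl ether 9 (not isolated), via lithium acetylide 10 (not isolated)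
Conditions: n-BuLi (2.3 equiv), Et2O, −78 → −40 °C; H2O, −78 °C
Reagents that add atoms: none
Why: β-Elimination of HCl followed by chlorine–lithium exchange is the standard passage from dichlorovinyl ethers to ynol ethers; protonation gives the terminal alkyne. The product is kept cold in solution and used at once, since aryl ynol ethers oligomerise.

Step 6
Reactants: 11 ethynyl ether ArAB–O–C≡CH
Product: 12 tributyl[1-(ArAB-oxy)ethenyl]stannane
Conditions: Bu3SnH, Pd(PPh3)4 (2 mol %), THF, 0 °C
Reagents that add atoms: tributyltin hydride, CCCC[SnH](CCCC)CCCC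
Why: Syn-hydrostannation of a 1-alkoxyalkyne under zerovalent palladium catalysis delivers hydride to the terminal carbon and tin to the oxygen-bearing carbon. The stannane is filtered through base-washed silica to avoid protodestannylation.

Step 7
Reactants: 12 tributyl[1-(ArAB-oxy)ethenyl]stannane; 13 dimethyl squarate
Product: 15 racemic 4-hydroxy-2,3-dimethoxy-4-[1-(ArAB-oxy)ethenyl]cyclobut-2-en-1-one, via vinyllithium 14 (not isolated)
Conditions: MeLi, THF, −78 °C; cannulate into 13, THF, −78 °C; aq. NH4Cl, −78 °C
Reagents that add atoms: none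
Why: Tin–lithium exchange gives 14 without deprotonating the ring hydrogens between two oxygens; 14 adds once to a carbonyl of the squarate (1,2-addition), the adduct alkoxide being unreactive at −78 °C. The new stereocenter is formed racemic and is destroyed in step 9.

Step 8
Reactants: 15 racemic 4-hydroxy-2,3-dimethoxy-4-[1-(ArAB-oxy)ethenyl]cyclobut-2-en-1-one
Product: 16 racemic 2,3-dimethoxy-4-(methoxymethoxy)-4-[1-(ArAB-oxy)ethenyl]cyclobut-2-en-1-one
Conditions: MOMCl, iPr2NEt, CH2Cl2, 0 °C → rt
Reagents that add atoms: chloromethyl methyl ether, COCCl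
Why: O-Alkylation of the tertiary alcohol under amine base; no acid is present, so the enol ether survives.

Step 9
Reactants: 16 racemic 2,3-dimethoxy-4-(methoxymethoxy)-4-[1-(ArAB-oxy)ethenyl]cyclobut-2-en-1-one
Product: 19 2,3-dimethoxy-4-(methoxymethoxy)-5-(ArAB-oxy)phenol, via dienylketene 17 (not isolated), via cyclohexadienone 18 (not isolated)
Conditions: p-xylene (0.01 M, degassed), 138 °C
Reagents that add atoms: none
Why: Heating opens the cyclobutenone bond between the carbonyl and the quaternary carbon by conrotatory four-electron electrocyclic ring opening to dienylketene 17; the closest known reaction type is the Moore rearrangement of 4-alkenyl-4-alkoxycyclobutenones. The methoxymethoxy group, a donor, rotates outward, so the 1-aryloxyvinyl group turns inward and lies cis to the ketene; this torquoselectivity is the one selectivity the step needs and is inherent in 4-oxy-substituted cyclobutenones. Disrotatory six-electron electrocyclization then joins the ketene carbon to the unsubstituted vinyl terminus, a six-membered ring closure that forms the ring C bond between carbons 3 and 4 and gives dienone 18. Tautomerisation of the CH2 group next to the carbonyl aromatises ring C and leaves the ketene oxygen as the free hydroxyl on carbon 4. Because the tertiary oxygen is capped, no hydroquinone forms and the para oxygens on carbons 1 and 4 emerge differentiated. The ring B oxygen rides in on the internal vinyl carbon and becomes the carbon 2 substituent, and the vinyl terminus is a CH2 group, so closure is not hindered. No stereocenter is formed; the racemic center of 16 becomes a ring carbon. High dilution and exclusion of air suppress capture of the ketene by product phenol and oxidation of the product.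

Step 10
Reactants: 19 2,3-dimethoxy-4-(methoxymethoxy)-5-(ArAB-oxy)phenol
Product: 20 1,2,3-trimethoxy-4-(methoxymethoxy)-5-(ArAB-oxy)benzene
Conditions: MeI, K2CO3, acetone, 56 °C
Reagents that add atoms: iodomethane, CI
Why: Williamson methylation of the only free phenol; the methoxymethyl ether is stable to base.

Step 11
Reactants: 20 1,2,3-trimethoxy-4-(methoxymethoxy)-5-(ArAB-oxy)benzene
Product: 21 2,3,4-trimethoxy-6-(ArAB-oxy)phenol (free hydroxyl on carbon 1 of ring C)
Conditions: HCl (cat.), MeOH, 50 °C
Reagents that add atoms: none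
Why: Acid-catalysed acetal exchange removes the methoxymethyl group; methyl and diaryl ethers are untouched.

Step 12
Reactants: 22 syringaldehyde (4-hydroxy-3,5-dimethoxybenzaldehyde); 23 (3,4,5-trimethoxyphenyl)boronic acid
Product: 24 3,5-dimethoxy-4-(3,4,5-trimethoxyphenoxy)benzaldehyde
Conditions: Cu(OAc)2 (20 mol %), pyridine, 4 Å molecular sieves, CH2Cl2, O2 (1 atm), rt
Reagents that add atoms: none
Why: Chan–Lam coupling; a phenol flanked by two methoxy groups is arylated at room temperature because the aryl group comes from an unhindered boronic acid, and the para formyl group makes the phenol less prone to oxidation.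

Step 13
Reactants: 24 3,5-dimethoxy-4-(3,4,5-trimethoxyphenoxy)benzaldehyde
Product: 26 3,5-dimethoxy-4-(3,4,5-trimethoxyphenoxy)phenol, via aryl formate 25 (not isolated)
Conditions: mCPBA, CH2Cl2, 0 °C → rt; K2CO3 (cat.), MeOH, rt
Reagents that add atoms: 3-chloroperoxybenzoic acid, O=C(OO)c1cccc(Cl)c1
Why: Baeyer–Villiger oxidation; the electron-rich aryl group migrates in preference to hydrogen, and methanolysis of the formate frees the phenol.

Step 14
Reactants: 26 3,5-dimethoxy-4-(3,4,5-trimethoxyphenoxy)phenol
Product: 27 ArFG N-isopropylcarbamate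
Conditions: iPrNCO, Et3N (cat.), CH2Cl2, rt
Reagents that add atoms: isopropyl isocyanate, CC(C)N=C=O
Why: Addition of the phenol to the isocyanate gives the carbamate that will direct metalation and can later be removed under mild base.

Step 15
Reactants: 27 ArFG N-isopropylcarbamate
Product: 31 3,5-dimethoxy-4-(3,4,5-trimethoxyphenoxy)-2-(trimethylsilyl)phenyl N-isopropylcarbamate, via N-silyl carbamate 28 (not isolated), via aryllithium 29 (not isolated), via N-silyl C-silyl carbamate 30 (not isolated)
Conditions: TBSOTf, TMEDA, Et2O, 0 °C → rt; n-BuLi, TMEDA, −78 °C; TMSCl, −78 °C → rt; aq. NaHSO4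
Reagents that add atoms: chlorotrimethylsilane, C[Si](C)(C)Cl
Why: Directed ortho-metalation; N-silylation masks the N–H, the carbamate directs lithiation to the position between itself and a methoxy group (the two ortho positions are equivalent), and the N–Si bond is hydrolysed on acidic work-up.

Step 16
Reactants: 31 3,5-dimethoxy-4-(3,4,5-trimethoxyphenoxy)-2-(trimethylsilyl)phenyl N-isopropylcarbamate
Product: 33 3,5-dimethoxy-4-(3,4,5-trimethoxyphenoxy)-2-(trimethylsilyl)phenyl trifluoromethanesulfonate, via silylphenol 32 (not isolated)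
Conditions: Et2NH, DBU, MeCN, 40 °C; PhNTf2, rt
Reagents that add atoms: N-phenylbis(trifluoromethanesulfonimide), O=S(=O)(N(c1ccccc1)S(=O)(=O)C(F)(F)F)C(F)(F)F
Why: DBU cleaves the N–H carbamate by elimination to the isocyanate, which diethylamine traps as a urea; the phenoxide is triflated in the same flask, giving the ortho-silylaryl triflate.

Step 17
Reactants: 34 2,3,4-trimethoxyphenol
Product: 35 6-iodo-2,3,4-trimethoxyphenol
Conditions: NIS, TsOH·H2O (cat.), MeCN, 0 °C, dark
Reagents that add atoms: N-iodosuccinimide, O=C1CCC(=O)N1I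
Why: Electrophilic iodination goes ortho to the hydroxyl, the strongest donor, whose para position is blocked; the other free carbon is activated only by ether oxygens.

Step 18
Reactants: 35 6-iodo-2,3,4-trimethoxyphenol; 33 3,5-dimethoxy-4-(3,4,5-trimethoxyphenoxy)-2-(trimethylsilyl)phenyl trifluoromethanesulfonate
Product: 37 1-iodo-3,4,5-trimethoxy-2-(ArFG-oxy)benzene (ArEFG–I), via aryne 36 (not isolated)
Conditions: CsF, MeCN, rt
Reagents that add atoms: none
Why: Fluoride-induced 1,2-elimination gives aryne 36, and the phenoxide adds at the aryne carbon remote from the flanking methoxy group, since the developing negative charge is stabilised next to that oxygen; the aryl anion is then protonated. Ortho-iodophenols are established partners in aryne O-arylation and the carbon–iodine bond is untouched.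

Step 19
Reactants: 37 1-iodo-3,4,5-trimethoxy-2-(ArFG-oxy)benzene; 38 3-hydroxy-4,5-dimethoxybenzaldehyde
Product: 39 3,4-dimethoxy-5-(ArEFG-oxy)benzaldehyde
Conditions: CuI (10 mol %), picolinic acid (20 mol %), K3PO4, DMSO, 90 °C, Ar
Reagents that add atoms: none
Why: Ullmann diaryl ether synthesis; iodide and phenol each carry only one ortho substituent, and the non-enolisable aldehyde is inert to phosphate base.

Step 20
Reactants: 39 3,4-dimethoxy-5-(ArEFG-oxy)benzaldehyde
Product: 41 3,4-dimethoxy-5-(ArEFG-oxy)phenol, via aryl formate 40 (not isolated)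
Conditions: mCPBA, CH2Cl2, 0 °C → rt; K2CO3 (cat.), MeOH, rt
Reagents that add atoms: 3-chloroperoxybenzoic acid, O=C(OO)c1cccc(Cl)c1
Why: Baeyer–Villiger oxidation with aryl migration, as in step 13, turns the formyl group into the hydroxyl on carbon 1 of ring D.

Step 21
Reactants: 41 3,4-dimethoxy-5-(ArEFG-oxy)phenol
Product: 42 3,4-dimethoxy-5-(ArEFG-oxy)phenyl N-isopropylcarbamate
Conditions: iPrNCO, Et3N (cat.), CH2Cl2, rt
Reagents that add atoms: isopropyl isocyanate, CC(C)N=C=O
Why: Carbamate formation as in step 14.

Step 22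
Reactants: 42 3,4-dimethoxy-5-(ArEFG-oxy)phenyl N-isopropylcarbamate
Product: 46 3,4-dimethoxy-5-(ArEFG-oxy)-2-(trimethylsilyl)phenyl N-isopropylcarbamate, via N-silyl carbamate 43 (not isolated), via aryllithium 44 (not isolated), via N-silyl C-silyl carbamate 45 (not isolated)
Conditions: TBSOTf, TMEDA, Et2O–THF, 0 °C → rt; n-BuLi, TMEDA, −78 °C; TMSCl, −78 °C → rt; aq. NaHSO4
Reagents that add atoms: chlorotrimethylsilane, C[Si](C)(C)Cl
Why: Directed ortho-metalation as in step 15; lithiation is expected between the carbamate and the methoxy group, the site known for 3-methoxyphenyl carbamates, the other ortho position being crowded by the large aryloxy group. Silylation at that other position would not change the outcome of step 24, because the aryne then formed is flanked by the aryloxy oxygen on carbon 5 and is likewise attacked at carbon 1.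

Step 23
Reactants: 46 3,4-dimethoxy-5-(ArEFG-oxy)-2-(trimethylsilyl)phenyl N-isopropylcarbamate
Product: 48 3,4-dimethoxy-5-(ArEFG-oxy)-2-(trimethylsilyl)phenyl trifluoromethanesulfonate, via silylphenol 47 (not isolated)
Conditions: Et2NH, DBU, MeCN, 40 °C; PhNTf2, rt
Reagents that add atoms: N-phenylbis(trifluoromethanesulfonimide), O=S(=O)(N(c1ccccc1)S(=O)(=O)C(F)(F)F)C(F)(F)F
Why: Carbamate cleavage and triflation in one flask, as in step 16.

Step 24
Reactants: 21 2,3,4-trimethoxy-6-(ArAB-oxy)phenol; 48 3,4-dimethoxy-5-(ArEFG-oxy)-2-(trimethylsilyl)phenyl trifluoromethanesulfonate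
Product: 50 heptamer octadecamethyl ether, via aryne 49 (not isolated)
Conditions: CsF, MeCN–THF, rt
Reagents that add atoms: none
Why: Aryne O-arylation; the phenoxide of 21 adds to carbon 1 of ring D, remote from the methoxy group on carbon 3, and protonation places hydrogen on carbon 2. The phenoxide has no free ortho or para carbon, so only the oxygen can be arylated, and the hindrance of the nucleophile matters little toward an aryne carbon flanked by hydrogen.

Step 25
Reactants: 50 heptamer octadecamethyl ether
Product: 51 CNP0130704.0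
Conditions: BBr3 (excess), CH2Cl2, −78 °C → rt; MeOH then H2O, 0 °C, Ar
Reagents that add atoms: none
Why: Lewis acid cleavage of aryl methyl ethers: BBr3 binds each methoxy oxygen and bromide removes the methyl group, while diaryl ethers are inert. Work-up and reverse-phase purification under argon protect the polyphenol.

## Compound list

1 | 4-bromo-2,6-dimethoxyphenol | Oc1c(OC)cc(Br)cc1OC | starting material
2 | 2-(benzyloxy)-5-bromo-1,3-dimethoxybenzene | COc1cc(Br)cc(OC)c1OCc1ccccc1 | intermediate
3 | 2,4,6-trimethoxyphenol | COc1cc(OC)c(O)c(OC)c1 | starting material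
4 | 2-(benzyloxy)-1,3-dimethoxy-5-(2,4,6-trimethoxyphenoxy)benzene | COc1cc(OC)c(Oc2cc(OC)c(OCc3ccccc3)c(OC)c2)c(OC)c1 | intermediate
5 | 2,6-dimethoxy-4-(2,4,6-trimethoxyphenoxy)phenol (ArAB–OH) | COc1cc(OC)c(Oc2cc(OC)c(O)c(OC)c2)c(OC)c1 | intermediate
6 | trichloroethylene | ClC=C(Cl)Cl | starting material
7 | dichloroacetylene | ClC#CCl | intermediate
8 | 2-{[(E)-1,2-dichloroethenyl]oxy}-1,3-dimethoxy-5-(2,4,6-trimethoxyphenoxy)benzene | Cl/C=C(/Cl)Oc1c(OC)cc(Oc2c(OC)cc(OC)cc2OC)cc1OC | intermediate
9 | 2-[(chloroethynyl)oxy]-1,3-dimethoxy-5-(2,4,6-trimethoxyphenoxy)benzene | ClC#COc1c(OC)cc(Oc2c(OC)cc(OC)cc2OC)cc1OC | intermediate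
10 | lithium 2-(ArAB-oxy)acetylide | [Li]C#COc1c(OC)cc(Oc2c(OC)cc(OC)cc2OC)cc1OC | intermediate
11 | 2-(ethynyloxy)-1,3-dimethoxy-5-(2,4,6-trimethoxyphenoxy)benzene | C#COc1c(OC)cc(Oc2c(OC)cc(OC)cc2OC)cc1OC | intermediate
12 | tributyl[1-(ArAB-oxy)ethenyl]stannane | C=C(Oc1c(OC)cc(Oc2c(OC)cc(OC)cc2OC)cc1OC)[Sn](CCCC)(CCCC)CCCC | intermediate
13 | dimethyl squarate (3,4-dimethoxycyclobut-3-ene-1,2-dione) | COC1=C(OC)C(=O)C1=O | starting material
14 | 1-(ArAB-oxy)ethenyllithium | [Li]C(=C)Oc1c(OC)cc(Oc2c(OC)cc(OC)cc2OC)cc1OC | intermediate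
15 | racemic 4-hydroxy-2,3-dimethoxy-4-[1-(ArAB-oxy)ethenyl]cyclobut-2-en-1-one | OC1(C(=C)Oc2c(OC)cc(Oc3c(OC)cc(OC)cc3OC)cc2OC)C(=O)C(OC)=C1OC | intermediate
16 | racemic 2,3-dimethoxy-4-(methoxymethoxy)-4-[1-(ArAB-oxy)ethenyl]cyclobut-2-en-1-one | COCOC1(C(=C)Oc2c(OC)cc(Oc3c(OC)cc(OC)cc3OC)cc2OC)C(=O)C(OC)=C1OC | intermediate
17 | (3Z)-2,3-dimethoxy-4-(methoxymethoxy)-5-(ArAB-oxy)hexa-1,3,5-trien-1-one | O=C=C(OC)/C(OC)=C(/OCOC)C(=C)Oc1c(OC)cc(Oc2c(OC)cc(OC)cc2OC)cc1OC | intermediate
18 | 2,3-dimethoxy-4-(methoxymethoxy)-5-(ArAB-oxy)cyclohexa-2,4-dien-1-one | O=C1CC(Oc2c(OC)cc(Oc3c(OC)cc(OC)cc3OC)cc2OC)=C(OCOC)C(OC)=C1OC | intermediate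
19 | 2,3-dimethoxy-4-(methoxymethoxy)-5-(ArAB-oxy)phenol | COCOc1c(OC)c(OC)c(O)cc1Oc1c(OC)cc(Oc2c(OC)cc(OC)cc2OC)cc1OC | intermediate
20 | 1,2,3-trimethoxy-4-(methoxymethoxy)-5-(ArAB-oxy)benzene | COCOc1c(OC)c(OC)c(OC)cc1Oc1c(OC)cc(Oc2c(OC)cc(OC)cc2OC)cc1OC | intermediate
21 | 2,3,4-trimethoxy-6-(ArAB-oxy)phenol | Oc1c(OC)c(OC)c(OC)cc1Oc1c(OC)cc(Oc2c(OC)cc(OC)cc2OC)cc1OC | intermediate
22 | syringaldehyde (4-hydroxy-3,5-dimethoxybenzaldehyde) | COc1cc(C=O)cc(OC)c1O | starting material
23 | (3,4,5-trimethoxyphenyl)boronic acid | COc1cc(B(O)O)cc(OC)c1OC | starting material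
24 | 3,5-dimethoxy-4-(3,4,5-trimethoxyphenoxy)benzaldehyde | COc1cc(C=O)cc(OC)c1Oc1cc(OC)c(OC)c(OC)c1 | intermediate
25 | 3,5-dimethoxy-4-(3,4,5-trimethoxyphenoxy)phenyl formate | COc1cc(OC=O)cc(OC)c1Oc1cc(OC)c(OC)c(OC)c1 | intermediate
26 | 3,5-dimethoxy-4-(3,4,5-trimethoxyphenoxy)phenol (ArFG–OH) | COc1cc(O)cc(OC)c1Oc1cc(OC)c(OC)c(OC)c1 | intermediate
27 | 3,5-dimethoxy-4-(3,4,5-trimethoxyphenoxy)phenyl N-isopropylcarbamate | COc1cc(OC(=O)NC(C)C)cc(OC)c1Oc1cc(OC)c(OC)c(OC)c1 | intermediate
28 | ArFG N-(tert-butyldimethylsilyl)-N-isopropylcarbamate | COc1cc(OC(=O)N(C(C)C)[Si](C)(C)C(C)(C)C)cc(OC)c1Oc1cc(OC)c(OC)c(OC)c1 | intermediate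
29 | 2-lithio derivative of 28 | COc1cc(OC(=O)N(C(C)C)[Si](C)(C)C(C)(C)C)c([Li])c(OC)c1Oc1cc(OC)c(OC)c(OC)c1 | intermediate
30 | 2-(trimethylsilyl) derivative of 28 | COc1cc(OC(=O)N(C(C)C)[Si](C)(C)C(C)(C)C)c([Si](C)(C)C)c(OC)c1Oc1cc(OC)c(OC)c(OC)c1 | intermediate
31 | 3,5-dimethoxy-4-(3,4,5-trimethoxyphenoxy)-2-(trimethylsilyl)phenyl N-isopropylcarbamate | COc1cc(OC(=O)NC(C)C)c([Si](C)(C)C)c(OC)c1Oc1cc(OC)c(OC)c(OC)c1 | intermediate
32 | 3,5-dimethoxy-4-(3,4,5-trimethoxyphenoxy)-2-(trimethylsilyl)phenol | COc1cc(O)c([Si](C)(C)C)c(OC)c1Oc1cc(OC)c(OC)c(OC)c1 | intermediate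
33 | 3,5-dimethoxy-4-(3,4,5-trimethoxyphenoxy)-2-(trimethylsilyl)phenyl trifluoromethanesulfonate | COc1cc(OS(=O)(=O)C(F)(F)F)c([Si](C)(C)C)c(OC)c1Oc1cc(OC)c(OC)c(OC)c1 | intermediate
34 | 2,3,4-trimethoxyphenol | COc1ccc(O)c(OC)c1OC | starting material
35 | 6-iodo-2,3,4-trimethoxyphenol | COc1cc(I)c(O)c(OC)c1OC | intermediate
36 | 3,5-dimethoxy-4-(3,4,5-trimethoxyphenoxy)benzyne (triple bond between carbons 1 and 2) | COC1=C(Oc2cc(OC)c(OC)c(OC)c2)C(OC)=CC#C1 | intermediate
37 | 1-iodo-3,4,5-trimethoxy-2-(ArFG-oxy)benzene (ArEFG–I) | COc1cc(I)c(Oc2cc(OC)c(Oc3cc(OC)c(OC)c(OC)c3)c(OC)c2)c(OC)c1OC | intermediate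
38 | 3-hydroxy-4,5-dimethoxybenzaldehyde | COc1cc(C=O)cc(O)c1OC | starting material
39 | 3,4-dimethoxy-5-(ArEFG-oxy)benzaldehyde | COc1cc(C=O)cc(Oc2cc(OC)c(OC)c(OC)c2Oc2cc(OC)c(Oc3cc(OC)c(OC)c(OC)c3)c(OC)c2)c1OC | intermediate
40 | 3,4-dimethoxy-5-(ArEFG-oxy)phenyl formate | COc1cc(OC=O)cc(Oc2cc(OC)c(OC)c(OC)c2Oc2cc(OC)c(Oc3cc(OC)c(OC)c(OC)c3)c(OC)c2)c1OC | intermediate
41 | 3,4-dimethoxy-5-(ArEFG-oxy)phenol | COc1cc(O)cc(Oc2cc(OC)c(OC)c(OC)c2Oc2cc(OC)c(Oc3cc(OC)c(OC)c(OC)c3)c(OC)c2)c1OC | intermediate
42 | 3,4-dimethoxy-5-(ArEFG-oxy)phenyl N-isopropylcarbamate | COc1cc(OC(=O)NC(C)C)cc(Oc2cc(OC)c(OC)c(OC)c2Oc2cc(OC)c(Oc3cc(OC)c(OC)c(OC)c3)c(OC)c2)c1OC | intermediate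
43 | N-(tert-butyldimethylsilyl) derivative of 42 | COc1cc(OC(=O)N(C(C)C)[Si](C)(C)C(C)(C)C)cc(Oc2cc(OC)c(OC)c(OC)c2Oc2cc(OC)c(Oc3cc(OC)c(OC)c(OC)c3)c(OC)c2)c1OC | intermediate
44 | 2-lithio derivative of 43 | COc1c([Li])c(OC(=O)N(C(C)C)[Si](C)(C)C(C)(C)C)cc(Oc2cc(OC)c(OC)c(OC)c2Oc2cc(OC)c(Oc3cc(OC)c(OC)c(OC)c3)c(OC)c2)c1OC | intermediate
45 | 2-(trimethylsilyl) derivative of 43 | COc1c([Si](C)(C)C)c(OC(=O)N(C(C)C)[Si](C)(C)C(C)(C)C)cc(Oc2cc(OC)c(OC)c(OC)c2Oc2cc(OC)c(Oc3cc(OC)c(OC)c(OC)c3)c(OC)c2)c1OC | intermediate
46 | 3,4-dimethoxy-5-(ArEFG-oxy)-2-(trimethylsilyl)phenyl N-isopropylcarbamate | COc1c([Si](C)(C)C)c(OC(=O)NC(C)C)cc(Oc2cc(OC)c(OC)c(OC)c2Oc2cc(OC)c(Oc3cc(OC)c(OC)c(OC)c3)c(OC)c2)c1OC | intermediate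
47 | 3,4-dimethoxy-5-(ArEFG-oxy)-2-(trimethylsilyl)phenol | COc1c([Si](C)(C)C)c(O)cc(Oc2cc(OC)c(OC)c(OC)c2Oc2cc(OC)c(Oc3cc(OC)c(OC)c(OC)c3)c(OC)c2)c1OC | intermediate
48 | 3,4-dimethoxy-5-(ArEFG-oxy)-2-(trimethylsilyl)phenyl trifluoromethanesulfonate | COc1c([Si](C)(C)C)c(OS(=O)(=O)C(F)(F)F)cc(Oc2cc(OC)c(OC)c(OC)c2Oc2cc(OC)c(Oc3cc(OC)c(OC)c(OC)c3)c(OC)c2)c1OC | intermediate
49 | 3,4-dimethoxy-5-(ArEFG-oxy)benzyne (triple bond between carbons 1 and 2 of ring D) | COC1=C(OC)C(Oc2cc(OC)c(OC)c(OC)c2Oc2cc(OC)c(Oc3cc(OC)c(OC)c(OC)c3)c(OC)c2)=CC#C1 | intermediate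
50 | heptamer octadecamethyl ether (rings A to G; every hydroxyl of 51 as its methyl ether) | COc1cc(OC)c(Oc2cc(OC)c(Oc3cc(OC)c(OC)c(OC)c3Oc3cc(OC)c(OC)c(Oc4cc(OC)c(OC)c(OC)c4Oc4cc(OC)c(Oc5cc(OC)c(OC)c(OC)c5)c(OC)c4)c3)c(OC)c2)c(OC)c1 | intermediate
51 | CNP0130704.0 | Oc1cc(O)c(Oc2cc(O)c(Oc3cc(O)c(O)c(O)c3Oc3cc(O)c(O)c(Oc4cc(O)c(O)c(O)c4Oc4cc(O)c(Oc5cc(O)c(O)c(O)c5)c(O)c4)c3)c(O)c2)c(O)c1 | target

## Step count and least certain steps

Total step count: 25. Longest linear sequence: 13 steps (steps 1 to 11, 24, 25; the branch through steps 12 to 16, 18 to 23, 24, 25 is equally long).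

Step 9 (key step). The ring-opened ketene may be captured by phenol already formed, giving esters, or the acetal may be lost at 138 °C, which would erase the differentiation of the para oxygens. Both are bimolecular or thermal side processes that compete with a closure in a crowded triene. Fallback: it sets out from alcohol 15, which is heated without a protecting group in toluene at 110 °C, the parent form of the rearrangement, to give 2,3-dimethoxy-5-(ArAB-oxy)benzene-1,4-diol F1. The hydroxyl on carbon 4, flanked by hydrogen, is then methylated selectively (MeI, one equivalent, Li2CO3, DMF) in preference to the hydroxyl on carbon 1, which is buried between methoxy and the large aryloxy group. The route is rejoined at 21.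

Step 7. Vinyllithium 14 carries a leaving group on the metalated carbon and may decompose by loss of lithium aryloxide before it meets 13; a second addition to the squarate is the other danger. Fallback: it sets out from 8, which is converted to acetylide 10 as in step 5 but not quenched; 10 is stable, is added to 13 at −78 °C and the alkoxide is trapped with MeOTf to give racemic 2,3,4-trimethoxy-4-[(ArAB-oxy)ethynyl]cyclobut-2-en-1-one F2. Semi-hydrogenation (H2, Pd/CaCO3 poisoned with Pb(OAc)2, quinoline) gives the (Z)-2-(ArAB-oxy)ethenyl compound F3, and heating in toluene at 110 °C closes ring C, now between carbons 1 and 2. The ketene oxygen becomes the free hydroxyl on carbon 1 and the route is rejoined at 21. The price is a Z-enol ether whose aryloxy group must turn inward during closure.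

Step 6. Tin may be delivered to the terminal carbon, or the ynol ether may oligomerise on palladium, because the aryloxy group polarises the alkyne less than an alkoxy group does. Fallback: it sets out from 11; HBr (from Me3SiBr and MeOH, CH2Cl2, −78 °C) adds in the Markovnikov sense, by protonation at the terminal carbon and capture of bromide at the oxygen-bearing carbon, to give 2-[(1-bromoethenyl)oxy]-1,3-dimethoxy-5-(2,4,6-trimethoxyphenoxy)benzene F4. Bromine–lithium exchange (t-BuLi, two equivalents, THF, −78 °C) gives 14, and the route is rejoined at 15.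

Step 24. The aryne may be consumed by fluoride, solvent or self-reaction faster than by the hindered and poorly soluble cesium phenoxide of 21. Fallback: it sets out from 41, which is triflated (Tf2O, pyridine) to 3,4-dimethoxy-5-(ArEFG-oxy)phenyl trifluoromethanesulfonate F5. F5 is coupled with 21 under palladium catalysis (Pd(OAc)2, 2-di-tert-butylphosphino-2',4',6'-triisopropylbiphenyl, K3PO4, toluene, 100 °C), and the route is rejoined at 50; steps 21 to 23 are then not needed.

Step 25. Cleavage of eighteen methyl ethers may stop short when partly demethylated aryl borates precipitate, and the product may oxidise during work-up. Fallback: it sets out from 50; the crude product of the BBr3 treatment is acetylated (Ac2O, pyridine) to the octadecaacetate F6, which can be chromatographed, and under-demethylated material is separated and treated again. Acid methanolysis (HCl, degassed MeOH) then releases 51.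

## Further compounds

F1 | step 9 | 2,3-dimethoxy-5-(ArAB-oxy)benzene-1,4-diol | Oc1c(OC)c(OC)c(O)cc1Oc1c(OC)cc(Oc2c(OC)cc(OC)cc2OC)cc1OC
F2 | step 7 | racemic 2,3,4-trimethoxy-4-[(ArAB-oxy)ethynyl]cyclobut-2-en-1-one | COC1(C#COc2c(OC)cc(Oc3c(OC)cc(OC)cc3OC)cc2OC)C(=O)C(OC)=C1OC
F3 | step 7 | racemic 2,3,4-trimethoxy-4-[(Z)-2-(ArAB-oxy)ethenyl]cyclobut-2-en-1-one | COC1(/C=C\Oc2c(OC)cc(Oc3c(OC)cc(OC)cc3OC)cc2OC)C(=O)C(OC)=C1OC
F4 | step 6 | 2-[(1-bromoethenyl)oxy]-1,3-dimethoxy-5-(2,4,6-trimethoxyphenoxy)benzene | BrC(=C)Oc1c(OC)cc(Oc2c(OC)cc(OC)cc2OC)cc1OC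
F5 | step 24 | 3,4-dimethoxy-5-(ArEFG-oxy)phenyl trifluoromethanesulfonate | COc1cc(OS(=O)(=O)C(F)(F)F)cc(Oc2cc(OC)c(OC)c(OC)c2Oc2cc(OC)c(Oc3cc(OC)c(OC)c(OC)c3)c(OC)c2)c1OC
F6 | step 25 | octadecaacetate of 51 | CC(=O)Oc1cc(OC(C)=O)c(Oc2cc(OC(C)=O)c(Oc3cc(OC(C)=O)c(OC(C)=O)c(OC(C)=O)c3Oc3cc(OC(C)=O)c(OC(C)=O)c(Oc4cc(OC(C)=O)c(OC(C)=O)c(OC(C)=O)c4Oc4cc(OC(C)=O)c(Oc5cc(OC(C)=O)c(OC(C)=O)c(OC(C)=O)c5)c(OC(C)=O)c4)c3)c(OC(C)=O)c2)c(OC(C)=O)c1
A1 | alternative 1 | [(C5H5)Ru(1,5-dichloro-2,3-dimethoxybenzene)]PF6 | COc1cc(Cl)cc(Cl)c1OC.[CH-]1C=CC=C1.[Ru+2].F[P-](F)(F)(F)(F)F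
A2 | alternative 1 | 3,4,5-trimethoxy-2-(ArFG-oxy)phenol | COc1cc(O)c(Oc2cc(OC)c(Oc3cc(OC)c(OC)c(OC)c3)c(OC)c2)c(OC)c1OC
A3 | alternative 1 | heptamer octadecamethyl ether (identical with 50) | COc1cc(OC)c(Oc2cc(OC)c(Oc3cc(OC)c(OC)c(OC)c3Oc3cc(OC)c(OC)c(Oc4cc(OC)c(OC)c(OC)c4Oc4cc(OC)c(Oc5cc(OC)c(OC)c(OC)c5)c(OC)c4)c3)c(OC)c2)c(OC)c1
A4 | alternative 2 | dimethyl 2-(hexamer-oxy)malonate (rings B to G as methyl ethers) | COC(=O)C(Oc1cc(OC)c(Oc2cc(OC)c(OC)c(OC)c2Oc2cc(OC)c(OC)c(Oc3cc(OC)c(OC)c(OC)c3Oc3cc(OC)c(Oc4cc(OC)c(OC)c(OC)c4)c(OC)c3)c2)c(OC)c1)C(=O)OC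
A5 | alternative 2 | dimethyl 3-oxopentanedioate | COC(=O)CC(=O)CC(=O)OC
A6 | alternative 2 | heptamer with ring A as dimethyl 2,4,6-trihydroxy-5-aryloxybenzene-1,3-dicarboxylate | COC(=O)c1c(O)c(C(=O)OC)c(O)c(Oc2cc(OC)c(Oc3cc(OC)c(OC)c(OC)c3Oc3cc(OC)c(OC)c(Oc4cc(OC)c(OC)c(OC)c4Oc4cc(OC)c(Oc5cc(OC)c(OC)c(OC)c5)c(OC)c4)c3)c(OC)c2)c1O
A7 | alternative 3 | racemic 4-methoxy-3-(ArEFG-oxy)cyclobut-2-en-1-one | COC1C(=O)C=C1Oc1cc(OC)c(OC)c(OC)c1Oc1cc(OC)c(Oc2cc(OC)c(OC)c(OC)c2)c(OC)c1
A8 | alternative 3 | 2-(ethynyloxy)-3,4,5-trimethoxy-1-(ArAB-oxy)benzene | C#COc1c(OC)c(OC)c(OC)cc1Oc1c(OC)cc(Oc2c(OC)cc(OC)cc2OC)cc1OC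
A9 | alternative 3 | heptamer heptadecamethyl ether with free hydroxyl on carbon 3 of ring D | COc1cc(OC)c(Oc2cc(OC)c(Oc3cc(OC)c(OC)c(OC)c3Oc3cc(O)c(OC)c(Oc4cc(OC)c(OC)c(OC)c4Oc4cc(OC)c(Oc5cc(OC)c(OC)c(OC)c5)c(OC)c4)c3)c(OC)c2)c(OC)c1
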